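**Strategy.** Ring C is disconnected at O1–C8a. Ring A carries C6-OMe, C7-O and C8-OMe arranged symmetrically about the C4a–C7 axis, so C5 and C8a are equivalent and can both start as bromine on a syringaldehyde-derived ring. The precursor is an acyclic 2-methoxy-1,3-diketone whose 2,6-dibromoaryl ketone becomes C4 and whose other ketone bears ring B. In one copper-catalysed operation the enolate oxygen of the ring B ketone displaces one of the two equivalent bromines, forming O1–C8a and the pyranone. The surviving bromine lies at C5, peri to C4=O, ready for hydroxylation. Benzyl ethers mask the C7, C2' and C4' hydroxyls until a final hydrogenolysis.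

Key step: step 9

Remark: compounds 4 and 9 are taken as catalogue chemicals. The target is achiral, and aldol 13 is carried on as a diastereomer mixture because both of its stereocentres become sp2 carbons in steps 8 and 9.

**Step 1**
Reactants: 1 syringaldehyde (4-hydroxy-3,5-dimethoxybenzaldehyde)
Product: 2 4-(benzyloxy)-3,5-dimethoxybenzaldehyde
Conditions: BnBr (1.1 equiv), K2CO3 (1.5 equiv), DMF, 60 °C
Reagents that add atoms: benzyl bromide, BrCc1ccccc1
Why: Williamson ether synthesis, in which the phenoxide of 1 (acidified by the para formyl group) is alkylated by benzyl bromide in an SN2 reaction.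

**Step 2**
Reactants: 2 4-(benzyloxy)-3,5-dimethoxybenzaldehyde
Product: 3 4-(benzyloxy)-2,6-dibromo-3,5-dimethoxybenzaldehyde
Conditions: Br2 (2.5 equiv), NaOAc (3 equiv), AcOH, 20 → 50 °C, dark; aq. Na2S2O3 work-up
Reagents that add atoms: bromine, BrBr
Why: Electrophilic aromatic bromination at C2 and C6, the only free ring positions and each ortho to one methoxy group and para to the other, while the acetate buffer removes HBr so that the benzyl ether (whose phenyl ring is far less nucleophilic) should survive.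

**Step 3**
Reactants: 4 3-(benzyloxy)-4-methoxybenzaldehyde
Product: 6 3-(benzyloxy)-4-methoxyphenol, via aryl formate 5 (not isolated)
Conditions: mCPBA (1.3 equiv), CH2Cl2, 0 °C → rt; then K2CO3 (0.2 equiv), MeOH, rt
Reagents that add atoms: 3-chloroperoxybenzoic acid, OOC(=O)c1cccc(Cl)c1
Why: Baeyer–Villiger (Dakin-type) oxidation, in which the electron-rich aryl group para to the methoxy group migrates to give aryl formate 5, which mild methanolysis cleaves to the phenol.

**Step 4**
Reactants: 6 3-(benzyloxy)-4-methoxyphenol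
Product: 7 2,4-bis(benzyloxy)-1-methoxybenzene
Conditions: BnBr (1.2 equiv), K2CO3 (2 equiv), DMF, 60 °C
Reagents that add atoms: benzyl bromide, BrCc1ccccc1
Why: Williamson ether synthesis on an unhindered phenoxide.

**Step 5**
Reactants: 7 2,4-bis(benzyloxy)-1-methoxybenzene
Product: 8 1,5-bis(benzyloxy)-2-bromo-4-methoxybenzene
Conditions: NBS (1.05 equiv), MeCN, 0 °C → rt, dark
Reagents that add atoms: N-bromosuccinimide, O=C1CCC(=O)N1Br
Why: Electrophilic aromatic bromination at C5 of 7, which is para to the 2-benzyloxy and ortho to the 4-benzyloxy group, whereas C3 is shielded between two benzyloxy groups and C6 is activated by the methoxy group alone.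

**Step 6**
Reactants: 8 1,5-bis(benzyloxy)-2-bromo-4-methoxybenzene; 9 N,2-dimethoxy-N-methylacetamide
Product: 11 1-[2,4-bis(benzyloxy)-5-methoxyphenyl]-2-methoxyethan-1-one, via aryllithium 10 (not isolated)
Conditions: n-BuLi (1.05 equiv), THF, −78 °C; then 9 (1.2 equiv), −78 → 0 °C; aq. NH4Cl
Reagents that add atoms: none
Why: Bromine–lithium exchange outruns any attack on the benzyl ethers at −78 °C, and the aryllithium adds once to the Weinreb amide, whose chelated tetrahedral adduct releases the ketone only on work-up (Weinreb ketone synthesis).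

**Step 7**
Reactants: 11 1-[2,4-bis(benzyloxy)-5-methoxyphenyl]-2-methoxyethan-1-one; 3 4-(benzyloxy)-2,6-dibromo-3,5-dimethoxybenzaldehyde
Product: 13 3-[4-(benzyloxy)-2,6-dibromo-3,5-dimethoxyphenyl]-1-[2,4-bis(benzyloxy)-5-methoxyphenyl]-3-hydroxy-2-methoxypropan-1-one (racemic syn/anti mixture), via lithium enolate 12 (not isolated)
Conditions: LiN(SiMe3)2 (1.1 equiv), THF, −78 °C; then 3 (1.05 equiv), −78 °C; aq. NH4Cl at −78 °C
Reagents that add atoms: none
Why: Directed aldol addition of a preformed chelated Z lithium enolate to a non-enolisable aldehyde, in which the two new stereocentres (C2 and C3 of the chain) are set without control because C3 is erased in step 8 and C2 in step 9.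

**Step 8**
Reactants: 13 3-[4-(benzyloxy)-2,6-dibromo-3,5-dimethoxyphenyl]-1-[2,4-bis(benzyloxy)-5-methoxyphenyl]-3-hydroxy-2-methoxypropan-1-one
Product: 14 1-[4-(benzyloxy)-2,6-dibromo-3,5-dimethoxyphenyl]-3-[2,4-bis(benzyloxy)-5-methoxyphenyl]-2-methoxypropane-1,3-dione (racemic, enolisable)
Conditions: Dess–Martin periodinane (1.5 equiv), NaHCO3, CH2Cl2, 0 °C → rt
Reagents that add atoms: none
Why: Dess–Martin oxidation of a β-hydroxy ketone to the 1,3-diketone under buffered, non-basic conditions that avoid retro-aldol cleavage, leaving one enolisable, racemic centre between the carbonyls.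

**Step 9**
Reactants: 14 1-[4-(benzyloxy)-2,6-dibromo-3,5-dimethoxyphenyl]-3-[2,4-bis(benzyloxy)-5-methoxyphenyl]-2-methoxypropane-1,3-dione
Product: 15 7-(benzyloxy)-2-[2,4-bis(benzyloxy)-5-methoxyphenyl]-5-bromo-3,6,8-trimethoxy-4H-chromen-4-one
Conditions: CuI (10 mol%), 1,10-phenanthroline (20 mol%), Cs2CO3 (1.5 equiv), 4 Å MS, 1,4-dioxane (0.05 M), 90 °C, Ar
Reagents that add atoms: none
Why: Cs2CO3 deprotonates the CH(OMe) carbon between the carbonyls and the enolate binds monovalent copper; the copper-bound oxygen of the ring B carbonyl lies next to an ortho C–Br bond of the aroyl group, copper inserts into it (oxidative addition to an aryl trivalent copper enolate) and C–O reductive elimination forms O1–C8a and frees monovalent copper. The closest known reaction type is the copper-catalysed intramolecular Ullmann-type O-arylation of 1-(2-haloaryl)-1,3-diketones to chromones and flavones. Ring C closes in a 6-exo-trig mode, the enolate oxygen attacking the sp2 carbon C8a while bromide leaves outside the ring. No stereocentre is formed, and the racemic centre of 14 becomes the sp2 carbon C3. The step needs O-arylation by the ring B side oxygen at one bromine only: the other enolate oxygen or the central carbon could reach a bromine only through a four-membered ring, the two bromines are interchanged by rotation about the aryl–carbonyl bond so either gives the same product, and once ring C is closed no nucleophile is left for the C5 bromine. High dilution and exclusion of water should keep intermolecular coupling and retro-Claisen cleavage down.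

**Step 10**
Reactants: 15 7-(benzyloxy)-2-[2,4-bis(benzyloxy)-5-methoxyphenyl]-5-bromo-3,6,8-trimethoxy-4H-chromen-4-one
Product: 16 7-(benzyloxy)-2-[2,4-bis(benzyloxy)-5-methoxyphenyl]-5-hydroxy-3,6,8-trimethoxy-4H-chromen-4-one
Conditions: Cu(acac)2 (10 mol%), N,N'-bis(4-hydroxy-2,6-dimethylphenyl)oxalamide (10 mol%), LiOH·H2O (3 equiv), DMSO/H2O (4:1), 80 °C, Ar; then 1 M HCl
Reagents that add atoms: lithium hydroxide, [Li+].[OH-]
Why: Ullmann-type copper-catalysed hydroxylation in which the C4 carbonyl peri to C5 chelates copper and assists insertion into the C5–Br bond, while benzyl and methyl ethers are inert to these conditions.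

**Step 11**
Reactants: 16 7-(benzyloxy)-2-[2,4-bis(benzyloxy)-5-methoxyphenyl]-5-hydroxy-3,6,8-trimethoxy-4H-chromen-4-one
Product: 17 5,7,2',4'-tetrahydroxy-3,6,8,5'-tetramethoxyflavone
Conditions: H2 (1 atm), 10% Pd/C, EtOAc/MeOH (1:1), rt
Reagents that add atoms: none
Why: Catalytic hydrogenolysis cleaves the three benzylic C–O bonds at C7, C2' and C4', while methyl ethers and the conjugated pyranone should be untouched at 1 atm of hydrogen.

**Compound list**
1 | syringaldehyde (4-hydroxy-3,5-dimethoxybenzaldehyde) | COc1cc(C=O)cc(OC)c1O | starting material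
2 | 4-(benzyloxy)-3,5-dimethoxybenzaldehyde | COc1cc(C=O)cc(OC)c1OCc1ccccc1 | intermediate
3 | 4-(benzyloxy)-2,6-dibromo-3,5-dimethoxybenzaldehyde | COc1c(Br)c(C=O)c(Br)c(OC)c1OCc1ccccc1 | intermediate
4 | 3-(benzyloxy)-4-methoxybenzaldehyde (O-benzylisovanillin) | COc1ccc(C=O)cc1OCc1ccccc1 | starting material
5 | 3-(benzyloxy)-4-methoxyphenyl formate | COc1ccc(OC=O)cc1OCc1ccccc1 | intermediate (not isolated)
6 | 3-(benzyloxy)-4-methoxyphenol | COc1ccc(O)cc1OCc1ccccc1 | intermediate
7 | 2,4-bis(benzyloxy)-1-methoxybenzene | COc1ccc(OCc2ccccc2)cc1OCc1ccccc1 | intermediate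
8 | 1,5-bis(benzyloxy)-2-bromo-4-methoxybenzene | COc1cc(Br)c(OCc2ccccc2)cc1OCc1ccccc1 | intermediate
9 | N,2-dimethoxy-N-methylacetamide | COCC(=O)N(C)OC | starting material
10 | [2,4-bis(benzyloxy)-5-methoxyphenyl]lithium | [Li]c1cc(OC)c(OCc2ccccc2)cc1OCc1ccccc1 | intermediate (not isolated)
11 | 1-[2,4-bis(benzyloxy)-5-methoxyphenyl]-2-methoxyethan-1-one | COCC(=O)c1cc(OC)c(OCc2ccccc2)cc1OCc1ccccc1 | intermediate
12 | lithium (Z)-1-[2,4-bis(benzyloxy)-5-methoxyphenyl]-2-methoxyethen-1-olate | [Li+].CO/C=C(\[O-])c1cc(OC)c(OCc2ccccc2)cc1OCc1ccccc1 | intermediate (not isolated)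
13 | 3-[4-(benzyloxy)-2,6-dibromo-3,5-dimethoxyphenyl]-1-[2,4-bis(benzyloxy)-5-methoxyphenyl]-3-hydroxy-2-methoxypropan-1-one (racemic syn/anti mixture) | COC(C(O)c1c(Br)c(OC)c(OCc2ccccc2)c(OC)c1Br)C(=O)c1cc(OC)c(OCc2ccccc2)cc1OCc1ccccc1 | intermediate
14 | 1-[4-(benzyloxy)-2,6-dibromo-3,5-dimethoxyphenyl]-3-[2,4-bis(benzyloxy)-5-methoxyphenyl]-2-methoxypropane-1,3-dione (racemic, enolisable) | COC(C(=O)c1c(Br)c(OC)c(OCc2ccccc2)c(OC)c1Br)C(=O)c1cc(OC)c(OCc2ccccc2)cc1OCc1ccccc1 | intermediate
15 | 7-(benzyloxy)-2-[2,4-bis(benzyloxy)-5-methoxyphenyl]-5-bromo-3,6,8-trimethoxy-4H-chromen-4-one | COc1cc(-c2oc3c(OC)c(OCc4ccccc4)c(OC)c(Br)c3c(=O)c2OC)c(OCc2ccccc2)cc1OCc1ccccc1 | intermediate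
16 | 7-(benzyloxy)-2-[2,4-bis(benzyloxy)-5-methoxyphenyl]-5-hydroxy-3,6,8-trimethoxy-4H-chromen-4-one | COc1cc(-c2oc3c(OC)c(OCc4ccccc4)c(OC)c(O)c3c(=O)c2OC)c(OCc2ccccc2)cc1OCc1ccccc1 | intermediate
17 | 5,7,2',4'-tetrahydroxy-3,6,8,5'-tetramethoxyflavone | COc1cc(-c2oc3c(OC)c(O)c(OC)c(O)c3c(=O)c2OC)c(O)cc1O | target

**Step count.** Total: 11 steps. Longest linear sequence: 9 steps (4 → 17, steps 3 to 11).

**Steps most likely to fail**

Step 9. Retro-Claisen cleavage of the diketone by base could outpace C–O coupling. Insertion of copper could be slow because the doubly ortho-substituted aroyl group is twisted out of the enolate plane. Intermolecular coupling at the second bromine could also compete. The fallback makes O1 a phenol before the diketone is built and closes ring C by acid-catalysed cyclodehydration. It sets out from 3. Copper-catalysed mono-hydroxylation under the step 10 conditions with 1.2 equiv LiOH should give 4-(benzyloxy)-2-bromo-6-hydroxy-3,5-dimethoxybenzaldehyde F1, since the first phenoxide deactivates the ring toward a second substitution. MOMCl and i-Pr2NEt in CH2Cl2 should give 4-(benzyloxy)-2-bromo-3,5-dimethoxy-6-(methoxymethoxy)benzaldehyde F2. Aldol addition of enolate 12 as in step 7 should give 3-[4-(benzyloxy)-2-bromo-3,5-dimethoxy-6-(methoxymethoxy)phenyl]-1-[2,4-bis(benzyloxy)-5-methoxyphenyl]-3-hydroxy-2-methoxypropan-1-one F3. Dess–Martin oxidation as in step 8 should give 1-[4-(benzyloxy)-2-bromo-3,5-dimethoxy-6-(methoxymethoxy)phenyl]-3-[2,4-bis(benzyloxy)-5-methoxyphenyl]-2-methoxypropane-1,3-dione F4. HCl in MeOH at 50 °C should remove the acetal to give 1-[4-(benzyloxy)-2-bromo-6-hydroxy-3,5-dimethoxyphenyl]-3-[2,4-bis(benzyloxy)-5-methoxyphenyl]-2-methoxypropane-1,3-dione F5, which cyclodehydrates in the same pot. The route is rejoined at 15.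

Step 10. Hydroxide could add at C2 and open the pyranone, followed by fragmentation of the resulting diketone. The chelating 5-hydroxy-4-ketone product could sequester the copper catalyst. Coupling could be slow at a carbon flanked by C6-OMe and C4a, and hydrodebromination could compete. The fallback replaces hydroxide by methoxide and then unmasks the phenol by chelation-controlled dealkylation. It sets out from 15. NaOMe (5 equiv) and CuBr (0.3 equiv) in DMF/MeOH at 110 °C (Ullmann methoxylation) should give 7-(benzyloxy)-2-[2,4-bis(benzyloxy)-5-methoxyphenyl]-3,5,6,8-tetramethoxy-4H-chromen-4-one F6. MgI2 etherate in toluene/THF at 60 °C should then cleave only the 5-OMe, which forms a six-membered magnesium chelate with the C4 carbonyl. The route is rejoined at 16.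

Step 2. The second bromination could stall because the formyl group and the first bromine deactivate the ring, and forcing it could brominate or cleave the benzyl ether. The fallback raises the nucleophilicity of the ring by changing the oxidation level of the side chain. It sets out from 2. NaBH4 in MeOH should give [4-(benzyloxy)-3,5-dimethoxyphenyl]methanol F7. NBS (2.2 equiv) in MeCN at rt should give [4-(benzyloxy)-2,6-dibromo-3,5-dimethoxyphenyl]methanol F8. Activated MnO2 in CH2Cl2 should oxidise the benzylic alcohol, and the route is rejoined at 3.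

**Further compounds**
F1 | step 9 | 4-(benzyloxy)-2-bromo-6-hydroxy-3,5-dimethoxybenzaldehyde | COc1c(Br)c(C=O)c(O)c(OC)c1OCc1ccccc1
F2 | step 9 | 4-(benzyloxy)-2-bromo-3,5-dimethoxy-6-(methoxymethoxy)benzaldehyde | COCOc1c(C=O)c(Br)c(OC)c(OCc2ccccc2)c1OC
F3 | step 9 | 3-[4-(benzyloxy)-2-bromo-3,5-dimethoxy-6-(methoxymethoxy)phenyl]-1-[2,4-bis(benzyloxy)-5-methoxyphenyl]-3-hydroxy-2-methoxypropan-1-one (racemic syn/anti mixture) | COCOc1c(C(O)C(OC)C(=O)c2cc(OC)c(OCc3ccccc3)cc2OCc2ccccc2)c(Br)c(OC)c(OCc2ccccc2)c1OC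
F4 | step 9 | 1-[4-(benzyloxy)-2-bromo-3,5-dimethoxy-6-(methoxymethoxy)phenyl]-3-[2,4-bis(benzyloxy)-5-methoxyphenyl]-2-methoxypropane-1,3-dione | COCOc1c(C(=O)C(OC)C(=O)c2cc(OC)c(OCc3ccccc3)cc2OCc2ccccc2)c(Br)c(OC)c(OCc2ccccc2)c1OC
F5 | step 9 | 1-[4-(benzyloxy)-2-bromo-6-hydroxy-3,5-dimethoxyphenyl]-3-[2,4-bis(benzyloxy)-5-methoxyphenyl]-2-methoxypropane-1,3-dione | COC(C(=O)c1c(O)c(OC)c(OCc2ccccc2)c(OC)c1Br)C(=O)c1cc(OC)c(OCc2ccccc2)cc1OCc1ccccc1
F6 | step 10 | 7-(benzyloxy)-2-[2,4-bis(benzyloxy)-5-methoxyphenyl]-3,5,6,8-tetramethoxy-4H-chromen-4-one | COc1cc(-c2oc3c(OC)c(OCc4ccccc4)c(OC)c(OC)c3c(=O)c2OC)c(OCc2ccccc2)cc1OCc1ccccc1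
F7 | step 2 | [4-(benzyloxy)-3,5-dimethoxyphenyl]methanol | COc1cc(CO)cc(OC)c1OCc1ccccc1
F8 | step 2 | [4-(benzyloxy)-2,6-dibromo-3,5-dimethoxyphenyl]methanol | COc1c(Br)c(CO)c(Br)c(OC)c1OCc1ccccc1
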